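**Retrosynthetic overview** (chromanone numbering of the target core: O1, C2–C4, C4a, C5–C8, C8a)
1. Last disconnections: ester hydrolysis; C6–prenyl by a catalyst-controlled dearomatising Tsuji–Trost allylation that sets quaternary C6; C6–CH2 by reductive alkylation of the only free arene position with the trans-cyclobutane aldehyde 23.
2. Pyranone ring: C2–C3 disconnection. A rhodium carbenoid at C3 (from a diazoketone on C4) inserts into the methine C–H of an isopropyl ether on O1.
3. Enabling feature: C2 is a fully substituted carbon carrying two methyls and the ring oxygen O1 (on C8a), and C3 is alpha to the C4 ketone on the neighbouring C4a. An O1-isopropyl group therefore holds a tertiary, oxygen-activated C–H 1,6 to the carbenoid carbon, and the site of that ether decides which oxygen carries the ring.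
4. Regiochemistry and the hexanoate C3 stereocentre come from a coumarin: Pechmann lactone ring on symmetric phloroglucinol, 7-O-pivalate, copper hydride conjugate reduction, phenol-directed formylation, then the pyranone ring; methanolysis opens the temporary lactone and frees the C5/C7 hydroxyls.
5. Cyclobutane ring: made separately by epoxynitrile 4-exo cyclisation of a resolved epoxide. Ring order: lactone (temporary), pyranone, cyclobutane (separate branch); the carbocycle is dearomatised last.

Key step: step 8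

Assumption: the ligand and catalyst enantiomers named in steps 3 and 12 are those expected to give the configuration drawn; the sense of induction is to be confirmed on the first product, and the antipode would be used otherwise. In step 20 the ligand enantiomer is the one that gives the configuration drawn, likewise to be confirmed on the first product.

Compounds 3–10 are described with coumarin numbering.

Step 1
Reactants: 1 phloroglucinol; 2 ethyl 3-oxohexanoate
Product: 3 5,7-dihydroxy-4-propyl-2H-chromen-2-one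
Conditions: conc. H2SO4, 0 °C → rt
Reagents that add atoms: none
Why: Pechmann condensation on a symmetric triphenol can give only one regioisomer and places the future side-chain carbon (C4) and the future C7 oxygen (lactone O) in one operation.

Step 2
Reactants: 3 5,7-dihydroxy-4-propyl-2H-chromen-2-one
Product: 4 5-hydroxy-2-oxo-4-propyl-2H-chromen-7-yl 2,2-dimethylpropanoate
Conditions: PivCl (1.05 equiv), pyridine, CH2Cl2, −20 → 0 °C
Reagents that add atoms: pivaloyl chloride, CC(C)(C)C(=O)Cl
Why: Selective O-acylation should occur at the more acidic, unhindered 7-OH, because the 5-OH is shielded by the peri propyl group.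

Step 3
Reactants: 4 5-hydroxy-2-oxo-4-propyl-2H-chromen-7-yl 2,2-dimethylpropanoate
Product: 5 (4R)-5-hydroxy-2-oxo-4-propyl-3,4-dihydro-2H-chromen-7-yl 2,2-dimethylpropanoate
Conditions: Cu(OAc)2·H2O (5 mol %), (S)-DTBM-SEGPHOS (5.5 mol %), (EtO)2MeSiH (4 equiv), t-BuOH (2 equiv), toluene, 0 °C → rt; then NH4F, MeOH
Reagents that add atoms: none
Why: Copper hydride asymmetric conjugate reduction of a 4-substituted coumarin (a beta-aryl-beta-alkyl enoate) should deliver hydride to the Si face of C4 under ligand control and so set the (R) centre; esters are inert and the free phenol is only silylated transiently.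

Step 4
Reactants: 5 (4R)-5-hydroxy-2-oxo-4-propyl-3,4-dihydro-2H-chromen-7-yl 2,2-dimethylpropanoate
Product: 6 (4R)-6-formyl-5-hydroxy-2-oxo-4-propyl-3,4-dihydro-2H-chromen-7-yl 2,2-dimethylpropanoate
Conditions: TiCl4 (2.2 equiv), Cl2CHOMe (1.2 equiv), CH2Cl2, 0 °C; then 1 M HCl
Reagents that add atoms: dichloromethyl methyl ether, COC(Cl)Cl; water, O
Why: Rieche formylation through the titanium phenoxide should deliver the electrophile ortho to the 5-oxygen, that is at C6, since C4a is substituted and C8 is flanked by two acyloxy groups and cannot be reached from the titanium centre.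

Step 5
Reactants: 6 (4R)-6-formyl-5-hydroxy-2-oxo-4-propyl-3,4-dihydro-2H-chromen-7-yl 2,2-dimethylpropanoate
Product: 7 (4R)-6-formyl-2-oxo-5-(propan-2-yloxy)-4-propyl-3,4-dihydro-2H-chromen-7-yl 2,2-dimethylpropanoate
Conditions: i-PrOH (3 equiv), PPh3 (2 equiv), DIAD (2 equiv), THF, 0 °C → rt
Reagents that add atoms: propan-2-ol, CC(C)O
Why: Mitsunobu etherification suits the acidic salicylaldehyde-type phenol and is neutral, so the aryl lactone and pivalate survive; it installs the future O1–C2 unit on the only free oxygen.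

Step 6
Reactants: 7 (4R)-6-formyl-2-oxo-5-(propan-2-yloxy)-4-propyl-3,4-dihydro-2H-chromen-7-yl 2,2-dimethylpropanoate
Product: 8 (4R)-7-[(2,2-dimethylpropanoyl)oxy]-2-oxo-5-(propan-2-yloxy)-4-propyl-3,4-dihydro-2H-chromene-6-carboxylic acid
Conditions: NaClO2, NaH2PO4, 2-methylbut-2-ene, t-BuOH/H2O, rt
Reagents that add atoms: sodium chlorite, [Na+].[O-]Cl=O
Why: Pinnick oxidation converts the hindered aryl aldehyde into the acid without touching esters or the benzylic stereocentre.

Step 7
Reactants: 8 (4R)-7-[(2,2-dimethylpropanoyl)oxy]-2-oxo-5-(propan-2-yloxy)-4-propyl-3,4-dihydro-2H-chromene-6-carboxylic acid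
Product: 10 (4R)-6-(2-diazoacetyl)-2-oxo-5-(propan-2-yloxy)-4-propyl-3,4-dihydro-2H-chromen-7-yl 2,2-dimethylpropanoate, via acid chloride 9 (not isolated)
Conditions: (COCl)2, DMF (cat.), CH2Cl2, 0 °C → rt; evaporate; CH2N2 (3 equiv), Et2O, 0 °C
Reagents that add atoms: oxalyl chloride (chlorine of 9), ClC(=O)C(=O)Cl; diazomethane, C=[N+]=[N-]
Why: Acylation of diazomethane by an aroyl chloride (first half of the Arndt–Eistert sequence) gives the diazomethyl ketone; no O–H is left to be methylated and the second equivalent of diazomethane takes up HCl.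

Step 8
Reactants: 10 (4R)-6-(2-diazoacetyl)-2-oxo-5-(propan-2-yloxy)-4-propyl-3,4-dihydro-2H-chromen-7-yl 2,2-dimethylpropanoate
Product: 11 (10R)-2,2-dimethyl-4,8-dioxo-10-propyl-3,4,9,10-tetrahydro-2H,8H-pyrano[2,3-f]chromen-5-yl 2,2-dimethylpropanoate
Conditions: Rh2(OAc)4 (1 mol %), CH2Cl2, 40 °C, slow addition of 10 (final 0.01 M)
Reagents that add atoms: none
Why: Rh2(OAc)4 (divalent rhodium) turns the diazoketone into an electrophilic rhodium carbenoid at C3 (target numbering), which inserts through a concerted, hydride-transfer-like three-centre transition state into the methine C–H of the O1-isopropyl group, so the C2–C3 bond and the gem-dimethyl carbon are made at once. The closest known reaction type is the dirhodium-catalysed intramolecular C–H insertion of ortho-alkoxyaryl diazomethyl ketones, which gives chroman-4-ones. The dihydropyranone ring closes as a six-membered ring by 1,6-insertion, the carbenoid carbon reaching the C–H carbon across C4, C4a, C8a and O1. No stereocentre is formed, because C2 carries two methyl groups, and the lactone stereocentre is not involved. The step needs chemoselectivity for this C–H bond over oxonium-ylide formation at O1, Wolff rearrangement and other insertions; the substrate secures it because the methine is the only C–H alpha to oxygen within reach and is tertiary, the other ortho oxygen is a pivalate without alpha C–H, the third oxygen is locked in the lactone, and no O–H or alkene is present. Only one oxygen of the arene carries an isopropyl group, so no regioisomeric pyranone can form.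

Step 9
Reactants: 11 (10R)-2,2-dimethyl-4,8-dioxo-10-propyl-3,4,9,10-tetrahydro-2H,8H-pyrano[2,3-f]chromen-5-yl 2,2-dimethylpropanoate
Product: 12 methyl (3R)-3-(5,7-dihydroxy-2,2-dimethyl-4-oxo-3,4-dihydro-2H-chromen-8-yl)hexanoate
Conditions: NaOMe (3 equiv), MeOH, 0 °C; then AcOH
Reagents that add atoms: methanol (as sodium methoxide), CO
Why: Methanolysis (transesterification) opens the aryl lactone to the methyl ester and removes the aryl pivalate in one operation, freeing both hydroxyls that flank C6; low temperature is chosen to avoid retro-oxa-Michael opening of the pyranone.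

Step 10
Reactants: 13 2,2-dimethylpent-4-enal
Product: 14 3,3-dimethylhex-5-enenitrile
Conditions: TosMIC, t-BuOK, DME, −40 °C → rt; then MeOH, reflux
Reagents that add atoms: p-toluenesulfonylmethyl isocyanide, Cc1ccc(cc1)S(=O)(=O)C[N+]#[C-]
Why: Van Leusen reductive cyanation homologates the non-enolisable aldehyde to the nitrile with one more carbon.

Step 11
Reactants: 14 3,3-dimethylhex-5-enenitrile
Product: 15 rac-3,3-dimethyl-4-(oxiran-2-yl)butanenitrile
Conditions: mCPBA, NaHCO3, CH2Cl2, 0 °C → rt
Reagents that add atoms: 3-chloroperbenzoic acid, OOC(=O)c1cccc(Cl)c1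
Why: Prilezhaev epoxidation of the terminal alkene; the nitrile is inert.

Step 12
Reactants: 15 rac-3,3-dimethyl-4-(oxiran-2-yl)butanenitrile
Product: 16 3,3-dimethyl-4-[(2R)-oxiran-2-yl]butanenitrile
Conditions: (R,R)-(salen)Co(OAc) (trivalent cobalt, 0.5 mol %), H2O (0.55 equiv), THF, 0 °C → rt
Reagents that add atoms: none
Why: Hydrolytic kinetic resolution should hydrolyse the (S)-epoxide selectively and leave the (R)-epoxide, which sets the absolute configuration of the cyclobutane.

Step 13
Reactants: 16 3,3-dimethyl-4-[(2R)-oxiran-2-yl]butanenitrile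
Product: 17 (1S,4R)-4-(hydroxymethyl)-2,2-dimethylcyclobutane-1-carbonitrile
Conditions: KN(SiMe3)2 (1.2 equiv), toluene, 0 °C → rt; then aq. NH4Cl
Reagents that add atoms: none
Why: Epoxynitrile cyclisation (4-exo-tet): the nitrile-stabilised carbanion attacks the internal epoxide carbon with inversion, the collinear SN2 geometry disfavouring the 5-endo mode; the nitrile-bearing centre can equilibrate, trans is expected, and any cis isomer converges in step 15.

Step 14
Reactants: 17 (1S,4R)-4-(hydroxymethyl)-2,2-dimethylcyclobutane-1-carbonitrile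
Product: 18 (1S,4R)-4-({[tert-butyl(dimethyl)silyl]oxy}methyl)-2,2-dimethylcyclobutane-1-carbonitrile
Conditions: TBSCl, imidazole, DMF, rt
Reagents that add atoms: tert-butyl(chloro)dimethylsilane, CC(C)(C)[Si](C)(C)Cl
Why: Silyl protection of the primary alcohol prevents lactol formation and alkoxide interference in the next two steps.

Step 15
Reactants: 18 (1S,4R)-4-({[tert-butyl(dimethyl)silyl]oxy}methyl)-2,2-dimethylcyclobutane-1-carbonitrile
Product: 20 1-[(1S,4R)-4-({[tert-butyl(dimethyl)silyl]oxy}methyl)-2,2-dimethylcyclobutyl]ethan-1-one, via lithium ketimide 19 (not isolated)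
Conditions: MeLi (2.5 equiv), Et2O, 0 °C → rt; aq. AcOH/NaOAc, rt; then K2CO3, MeOH, rt
Reagents that add atoms: methyllithium, [Li]C; water, O
Why: Organolithium addition to the nitrile and hydrolysis of the ketimide give the methyl ketone, and base equilibration through the enolate should place the acetyl group trans to the neighbouring silyloxymethyl group, which sets the second cyclobutane centre.

Step 16
Reactants: 20 1-[(1S,4R)-4-({[tert-butyl(dimethyl)silyl]oxy}methyl)-2,2-dimethylcyclobutyl]ethan-1-one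
Product: 21 tert-butyl{[(1R,2R)-3,3-dimethyl-2-(prop-1-en-2-yl)cyclobutyl]methoxy}dimethylsilane
Conditions: Ph3PCH3Br, KOt-Bu, THF, 0 → 50 °C
Reagents that add atoms: methyltriphenylphosphonium bromide, C[P+](c1ccccc1)(c1ccccc1)c1ccccc1.[Br-]
Why: Wittig methylenation turns the acetyl group into the isopropenyl group; the trans arrangement is the thermodynamic one, so the basic conditions should not erode it.

Step 17
Reactants: 21 tert-butyl{[(1R,2R)-3,3-dimethyl-2-(prop-1-en-2-yl)cyclobutyl]methoxy}dimethylsilane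
Product: 22 [(1R,2R)-3,3-dimethyl-2-(prop-1-en-2-yl)cyclobutyl]methanol
Conditions: Bu4NF, THF, rt
Reagents that add atoms: none
Why: Fluoride desilylation frees the primary alcohol without affecting the alkene.

Step 18
Reactants: 22 [(1R,2R)-3,3-dimethyl-2-(prop-1-en-2-yl)cyclobutyl]methanol
Product: 23 (1R,2R)-3,3-dimethyl-2-(prop-1-en-2-yl)cyclobutane-1-carbaldehyde
Conditions: Dess–Martin periodinane, NaHCO3, CH2Cl2, 0 °C → rt
Reagents that add atoms: none
Why: Dess–Martin oxidation gives the aldehyde under buffered, non-epimerising conditions; the trans isomer is in any case the more stable one.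

Step 19
Reactants: 12 methyl (3R)-3-(5,7-dihydroxy-2,2-dimethyl-4-oxo-3,4-dihydro-2H-chromen-8-yl)hexanoate; 23 (1R,2R)-3,3-dimethyl-2-(prop-1-en-2-yl)cyclobutane-1-carbaldehyde
Product: 25 methyl (3R)-3-(6-{[(1S,2R)-3,3-dimethyl-2-(prop-1-en-2-yl)cyclobutyl]methyl}-5,7-dihydroxy-2,2-dimethyl-4-oxo-3,4-dihydro-2H-chromen-8-yl)hexanoate, via ortho-quinone methide 24 (not isolated)
Conditions: 23 (1.2 equiv), L-proline (20 mol %), Hantzsch ester (1.3 equiv), CH2Cl2, rt
Reagents that add atoms: none
Why: Three-component reductive alkylation (Knoevenagel-type condensation, then transfer hydrogenation of the quinone methide by the Hantzsch ester) should work because C6 is the only free position and is flanked by two hydroxyls like C2 of a cyclic 1,3-dione; neither cyclobutane centre is involved in bond making.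

Step 20
Reactants: 25 methyl (3R)-3-(6-{[(1S,2R)-3,3-dimethyl-2-(prop-1-en-2-yl)cyclobutyl]methyl}-5,7-dihydroxy-2,2-dimethyl-4-oxo-3,4-dihydro-2H-chromen-8-yl)hexanoate
Product: 26 methyl (3R)-3-[(6R)-6-{[(1S,2R)-3,3-dimethyl-2-(prop-1-en-2-yl)cyclobutyl]methyl}-5-hydroxy-2,2-dimethyl-6-(3-methylbut-2-en-1-yl)-4,7-dioxo-3,4,6,7-tetrahydro-2H-chromen-8-yl]hexanoate
Conditions: Pd2(dba)3·CHCl3 (2.5 mol %), DACH-phenyl Trost ligand (7.5 mol %, the enantiomer that delivers the (6R) product), methyl 3-methylbut-2-en-1-yl carbonate (1.3 equiv), THF, 0 °C → rt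
Reagents that add atoms: methyl 3-methylbut-2-en-1-yl carbonate, COC(=O)OCC=C(C)C
Why: Dearomatising asymmetric Tsuji–Trost allylation: the phenoxide, generated by the methoxide released on ionisation, attacks the unsubstituted terminus of the prenyl complex of zerovalent palladium at C6, the doubly oxygen-flanked carbon, and the chiral ligand pocket should select the face that gives (6R), since the existing stereocentres are too remote to do so.

Step 21
Reactants: 26 methyl (3R)-3-[(6R)-6-{[(1S,2R)-3,3-dimethyl-2-(prop-1-en-2-yl)cyclobutyl]methyl}-5-hydroxy-2,2-dimethyl-6-(3-methylbut-2-en-1-yl)-4,7-dioxo-3,4,6,7-tetrahydro-2H-chromen-8-yl]hexanoate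
Product: 27 (3R)-3-[(6R)-6-{[(1S,2R)-3,3-dimethyl-2-(prop-1-en-2-yl)cyclobutyl]methyl}-5-hydroxy-2,2-dimethyl-6-(3-methylbut-2-en-1-yl)-4,7-dioxo-3,4,6,7-tetrahydro-2H-chromen-8-yl]hexanoic acid
Conditions: LiOH·H2O (5 equiv), THF/H2O 3:1, 0 °C → rt; then 1 M HCl to pH 3
Reagents that add atoms: lithium hydroxide, [Li+].[OH-]
Why: Saponification of the unhindered methyl ester; the enolised triketone is present as its anion in base, which protects it from retro-Claisen cleavage, and no stereocentre is epimerisable.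

**Compound list**
1 | phloroglucinol | Oc1cc(O)cc(O)c1 | starting material
2 | ethyl 3-oxohexanoate | CCCC(=O)CC(=O)OCC | starting material
3 | 5,7-dihydroxy-4-propyl-2H-chromen-2-one | CCCC1=CC(=O)Oc2cc(O)cc(O)c12 | intermediate
4 | 5-hydroxy-2-oxo-4-propyl-2H-chromen-7-yl 2,2-dimethylpropanoate | CCCC1=CC(=O)Oc2cc(OC(=O)C(C)(C)C)cc(O)c12 | intermediate
5 | (4R)-5-hydroxy-2-oxo-4-propyl-3,4-dihydro-2H-chromen-7-yl 2,2-dimethylpropanoate | CCC[C@@H]1CC(=O)Oc2cc(OC(=O)C(C)(C)C)cc(O)c12 | intermediate
6 | (4R)-6-formyl-5-hydroxy-2-oxo-4-propyl-3,4-dihydro-2H-chromen-7-yl 2,2-dimethylpropanoate | CCC[C@@H]1CC(=O)Oc2cc(OC(=O)C(C)(C)C)c(C=O)c(O)c12 | intermediate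
7 | (4R)-6-formyl-2-oxo-5-(propan-2-yloxy)-4-propyl-3,4-dihydro-2H-chromen-7-yl 2,2-dimethylpropanoate | CCC[C@@H]1CC(=O)Oc2cc(OC(=O)C(C)(C)C)c(C=O)c(OC(C)C)c12 | intermediate
8 | (4R)-7-[(2,2-dimethylpropanoyl)oxy]-2-oxo-5-(propan-2-yloxy)-4-propyl-3,4-dihydro-2H-chromene-6-carboxylic acid | CCC[C@@H]1CC(=O)Oc2cc(OC(=O)C(C)(C)C)c(C(=O)O)c(OC(C)C)c12 | intermediate
9 | acid chloride of 8 (not isolated) | CCC[C@@H]1CC(=O)Oc2cc(OC(=O)C(C)(C)C)c(C(Cl)=O)c(OC(C)C)c12 | intermediate
10 | (4R)-6-(2-diazoacetyl)-2-oxo-5-(propan-2-yloxy)-4-propyl-3,4-dihydro-2H-chromen-7-yl 2,2-dimethylpropanoate | CCC[C@@H]1CC(=O)Oc2cc(OC(=O)C(C)(C)C)c(C(=O)C=[N+]=[N-])c(OC(C)C)c12 | intermediate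
11 | (10R)-2,2-dimethyl-4,8-dioxo-10-propyl-3,4,9,10-tetrahydro-2H,8H-pyrano[2,3-f]chromen-5-yl 2,2-dimethylpropanoate (pyranone fused at C5–O/C6 of the dihydrocoumarin) | CCC[C@@H]1CC(=O)Oc2cc(OC(=O)C(C)(C)C)c3C(=O)CC(C)(C)Oc3c12 | intermediate
12 | methyl (3R)-3-(5,7-dihydroxy-2,2-dimethyl-4-oxo-3,4-dihydro-2H-chromen-8-yl)hexanoate | CCC[C@H](CC(=O)OC)c1c(O)cc(O)c2C(=O)CC(C)(C)Oc12 | intermediate
13 | 2,2-dimethylpent-4-enal | C=CCC(C)(C)C=O | starting material
14 | 3,3-dimethylhex-5-enenitrile | C=CCC(C)(C)CC#N | intermediate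
15 | rac-3,3-dimethyl-4-(oxiran-2-yl)butanenitrile (racemic) | N#CCC(C)(C)CC1CO1 | intermediate
16 | 3,3-dimethyl-4-[(2R)-oxiran-2-yl]butanenitrile | N#CCC(C)(C)C[C@@H]1CO1 | intermediate
17 | (1S,4R)-4-(hydroxymethyl)-2,2-dimethylcyclobutane-1-carbonitrile | N#C[C@H]1[C@H](CO)CC1(C)C | intermediate
18 | (1S,4R)-4-({[tert-butyl(dimethyl)silyl]oxy}methyl)-2,2-dimethylcyclobutane-1-carbonitrile | N#C[C@H]1[C@H](CO[Si](C)(C)C(C)(C)C)CC1(C)C | intermediate
19 | lithium ketimide from 18 and methyllithium (not isolated) | CC(=N[Li])[C@H]1[C@H](CO[Si](C)(C)C(C)(C)C)CC1(C)C | intermediate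
20 | 1-[(1S,4R)-4-({[tert-butyl(dimethyl)silyl]oxy}methyl)-2,2-dimethylcyclobutyl]ethan-1-one | CC(=O)[C@H]1[C@H](CO[Si](C)(C)C(C)(C)C)CC1(C)C | intermediate
21 | tert-butyl{[(1R,2R)-3,3-dimethyl-2-(prop-1-en-2-yl)cyclobutyl]methoxy}dimethylsilane | C=C(C)[C@H]1[C@H](CO[Si](C)(C)C(C)(C)C)CC1(C)C | intermediate
22 | [(1R,2R)-3,3-dimethyl-2-(prop-1-en-2-yl)cyclobutyl]methanol | C=C(C)[C@H]1[C@H](CO)CC1(C)C | intermediate
23 | (1R,2R)-3,3-dimethyl-2-(prop-1-en-2-yl)cyclobutane-1-carbaldehyde | C=C(C)[C@H]1[C@H](C=O)CC1(C)C | intermediate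
24 | ortho-quinone methide from 12 and 23 (not isolated; exocyclic alkene geometry not defined) | C=C(C)[C@H]1[C@H](C=C2C(=O)C([C@H](CCC)CC(=O)OC)=C3OC(C)(C)CC(=O)C3=C2O)CC1(C)C | intermediate
25 | methyl (3R)-3-(6-{[(1S,2R)-3,3-dimethyl-2-(prop-1-en-2-yl)cyclobutyl]methyl}-5,7-dihydroxy-2,2-dimethyl-4-oxo-3,4-dihydro-2H-chromen-8-yl)hexanoate | C=C(C)[C@H]1[C@H](Cc2c(O)c([C@H](CCC)CC(=O)OC)c3OC(C)(C)CC(=O)c3c2O)CC1(C)C | intermediate
26 | methyl (3R)-3-[(6R)-6-{[(1S,2R)-3,3-dimethyl-2-(prop-1-en-2-yl)cyclobutyl]methyl}-5-hydroxy-2,2-dimethyl-6-(3-methylbut-2-en-1-yl)-4,7-dioxo-3,4,6,7-tetrahydro-2H-chromen-8-yl]hexanoate | C=C(C)[C@H]1[C@H](C[C@]2(CC=C(C)C)C(=O)C([C@H](CCC)CC(=O)OC)=C3OC(C)(C)CC(=O)C3=C2O)CC1(C)C | intermediate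
27 | (3R)-3-[(6R)-6-{[(1S,2R)-3,3-dimethyl-2-(prop-1-en-2-yl)cyclobutyl]methyl}-5-hydroxy-2,2-dimethyl-6-(3-methylbut-2-en-1-yl)-4,7-dioxo-3,4,6,7-tetrahydro-2H-chromen-8-yl]hexanoic acid | C=C(C)[C@H]1[C@H](C[C@]2(CC=C(C)C)C(=O)C([C@H](CCC)CC(=O)O)=C3OC(C)(C)CC(=O)C3=C2O)CC1(C)C | target

**Step count**
Total: 21 steps. Longest linear sequence: 12 steps (steps 1–9, then 19–21); the cyclobutane branch (steps 10–18, then 19–21) is equally long.

**Steps most likely to fail**

Step 8. The carbenoid may be captured by the lone pair of O1 (oxonium ylide, then 1,2-shift of the isopropyl group or loss of propene) or undergo Wolff rearrangement instead of C–H insertion. The fallback sets out from 5 and returns at 11, replacing steps 4–8. Titanium-phenoxide-directed ortho C-acylation of 5 with 3-methylbut-2-enoyl chloride (TiCl4, CH2Cl2) would give the enone phenol (4R)-5-hydroxy-6-(3-methylbut-2-enoyl)-2-oxo-4-propyl-3,4-dihydro-2H-chromen-7-yl 2,2-dimethylpropanoate F1. Intramolecular oxa-Michael addition of the C5 hydroxyl (acid resin, or already on the titanium phenoxide) then closes the pyranone to 11.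

Step 20. Facial discrimination at the planar C6 nucleophile may be poor, and O-allylation or attack at the tertiary allyl terminus may compete. The fallback sets out from 25 and returns at 26. It is an alkylation with prenyl bromide under chiral phase-transfer catalysis (cinchonidinium-derived quaternary ammonium salt, 50% aq. KOH, toluene, −20 °C), where a chiral ion pair and not a palladium allyl complex selects the face. Since three stereocentres are already in place, the C6 epimers of 26 are diastereomers and any minor epimer would be removed by preparative chromatography.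

Step 19. The quinone methide may tautomerise to the styrene-type alkene (losing the adjacent cyclobutane centre), add a second arene, or fail to form on this chelated phenol. The fallback sets out from 12 and from alcohol 22 (step 18 is then not needed) and returns at 25. Bromination of 12 at C6 (NBS, MeCN, 0 °C) would give methyl (3R)-3-(6-bromo-5,7-dihydroxy-2,2-dimethyl-4-oxo-3,4-dihydro-2H-chromen-8-yl)hexanoate F2, and acetylation (Ac2O, pyridine, DMAP) the diacetate methyl (3R)-3-[5,7-bis(acetyloxy)-6-bromo-2,2-dimethyl-4-oxo-3,4-dihydro-2H-chromen-8-yl]hexanoate F3. Alcohol 22 would be converted (I2, PPh3, imidazole) into (2R,3R)-3-(iodomethyl)-1,1-dimethyl-2-(prop-1-en-2-yl)cyclobutane F4. Iodine–lithium exchange (t-BuLi, Et2O, −78 °C) and ZnCl2 would give {[(1R,2R)-3,3-dimethyl-2-(prop-1-en-2-yl)cyclobutyl]methyl}zinc chloride F5, a polar route that avoids a ring-opening cyclobutylcarbinyl radical. Negishi coupling of F3 with F5 (Pd(OAc)2, CPhos, THF, rt) would give methyl (3R)-3-[5,7-bis(acetyloxy)-6-{[(1S,2R)-3,3-dimethyl-2-(prop-1-en-2-yl)cyclobutyl]methyl}-2,2-dimethyl-4-oxo-3,4-dihydro-2H-chromen-8-yl]hexanoate F6, and K2CO3/MeOH would remove the acetates to give 25.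

**Further compounds**
F1 | step 8 | (4R)-5-hydroxy-6-(3-methylbut-2-enoyl)-2-oxo-4-propyl-3,4-dihydro-2H-chromen-7-yl 2,2-dimethylpropanoate | CCC[C@@H]1CC(=O)Oc2cc(OC(=O)C(C)(C)C)c(C(=O)C=C(C)C)c(O)c12
F2 | step 19 | methyl (3R)-3-(6-bromo-5,7-dihydroxy-2,2-dimethyl-4-oxo-3,4-dihydro-2H-chromen-8-yl)hexanoate | CCC[C@H](CC(=O)OC)c1c(O)c(Br)c(O)c2C(=O)CC(C)(C)Oc12
F3 | step 19 | methyl (3R)-3-[5,7-bis(acetyloxy)-6-bromo-2,2-dimethyl-4-oxo-3,4-dihydro-2H-chromen-8-yl]hexanoate | CCC[C@H](CC(=O)OC)c1c(OC(C)=O)c(Br)c(OC(C)=O)c2C(=O)CC(C)(C)Oc12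
F4 | step 19 | (2R,3R)-3-(iodomethyl)-1,1-dimethyl-2-(prop-1-en-2-yl)cyclobutane | C=C(C)[C@H]1[C@H](CI)CC1(C)C
F5 | step 19 | {[(1R,2R)-3,3-dimethyl-2-(prop-1-en-2-yl)cyclobutyl]methyl}zinc chloride | C=C(C)[C@H]1[C@H](C[Zn]Cl)CC1(C)C
F6 | step 19 | methyl (3R)-3-[5,7-bis(acetyloxy)-6-{[(1S,2R)-3,3-dimethyl-2-(prop-1-en-2-yl)cyclobutyl]methyl}-2,2-dimethyl-4-oxo-3,4-dihydro-2H-chromen-8-yl]hexanoate | C=C(C)[C@H]1[C@H](Cc2c(OC(C)=O)c([C@H](CCC)CC(=O)OC)c3OC(C)(C)CC(=O)c3c2OC(C)=O)CC1(C)C
F0 | step 20 | none | none
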